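**Plan**

1. Retrosynthesis: the interflavanyl bond C4 (ring C)–C6 (ring D) is cut first. This gives two copies of one protected 2,3-cis-3,4-trans-7,8,3',4'-tetraoxygenated flavan-3,4-diol: the free 4-ol as C4-cation precursor and its 4-O-silyl ether as nucleophile.
2. In that monomer the aryl ether bond O1–C8a and the C8–O bond are cut together, leading back to an acyclic all-syn 1,3-diarylpropane-1,2,3-triol derivative whose ring-A precursor is a plain 2-fluoro-4-benzyloxyphenyl group. This chain is cut at C2–aryl (ring B) and at C3–C4 (glycolate aldol).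
3. Forward: Evans glycolate aldol (C3–C4), chelation-controlled aryl Grignard addition (C2), then ring C is closed on a C8a≡C8 aryne with oxygenation of C8 in the same flask. The same chroman then serves as both halves; Friedel–Crafts union, hydrogenolysis and desilylation finish the route.
4. Enabling feature: ring A (and ring D) carries three contiguous oxygens, O1 on C8a, OH on C8 and OH on C7. The C8a–C8 pair lies between C4a, which carries the C4–C3–C2–O tether, and the 7-oxygen, so an aryne across C8a≡C8 takes up the tethered oxygen at C8a and an oxygen electrophile at C8.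
5. Stereochemistry: C3 and C4 come from the (R)-oxazolidinone-controlled syn aldol, C2 from Cram-chelate addition. Ring closure makes the O–aryl bond and so retains C2 (syn becomes 2,3-cis). The upper C4 is set by attack anti to the axial 3-benzyloxy group (3,4-trans).

Key step: step 8

Remark: flavan numbering is used; rings A/C/B belong to the upper (4-aryl) unit and D/F/E to the lower (3,4-diol) unit. C6 of ring D (para to O1, ortho to the 7-oxygen) is assumed to be the most nucleophilic arene carbon of the 4-O-silyl monomer.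

**Route**

Step 1
Reactants: 1 2-fluoro-4-hydroxybenzaldehyde
Product: 2 4-(benzyloxy)-2-fluorobenzaldehyde
Conditions: BnBr, K2CO3, DMF, rt
Reagents that add atoms: benzyl bromide BrCc1ccccc1
Why: Williamson ether synthesis of the phenol, whose phenoxide (para to the formyl group) is benzylated far faster than carbonate or phenoxide can displace the aryl fluoride at room temperature.

Step 2
Reactants: 3 (R)-4-benzyloxazolidin-2-one; 4 benzyloxyacetyl chloride
Product: 6 (R)-4-benzyl-3-[2-(benzyloxy)acetyl]oxazolidin-2-one, via N-lithiated oxazolidinone 5 (not isolated)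
Conditions: n-BuLi, THF, −78 °C; then 4, −78 → 0 °C
Reagents that add atoms: none
Why: N-acylation of the lithiated oxazolidinone by the acid chloride (preparation of an Evans glycolate imide) at low temperature, which leaves the auxiliary stereocentre untouched.

Step 3
Reactants: 6 (R)-4-benzyl-3-[2-(benzyloxy)acetyl]oxazolidin-2-one; 2 4-(benzyloxy)-2-fluorobenzaldehyde
Product: 9 (R)-4-benzyl-3-[(2R,3S)-2-(benzyloxy)-3-[4-(benzyloxy)-2-fluorophenyl]-3-hydroxypropanoyl]oxazolidin-2-one, via dibutylboron Z-enolate 7 (not isolated), via dibutylboron aldolate 8 (not isolated)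
Conditions: n-Bu2BOTf, Et3N, CH2Cl2, −78 → 0 °C; 2, −78 → 0 °C; then pH 7 buffer, MeOH, 30% H2O2, 0 °C
Reagents that add atoms: none
Why: Evans syn-aldol reaction: the Z boron enolate 7 reacts through a Zimmerman–Traxler chair in which the benzyl group of the (R)-auxiliary shields one enolate face, setting the α-carbon (R, future flavan C3) and the carbinol carbon (S, future flavan C4) in the syn relation that becomes 3,4-trans in the ring.

Step 4
Reactants: 9 the syn-aldol adduct
Product: 10 (R)-4-benzyl-3-[(2R,3S)-2-(benzyloxy)-3-[4-(benzyloxy)-2-fluorophenyl]-3-(tert-butyldimethylsilyloxy)propanoyl]oxazolidin-2-one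
Conditions: TBSOTf, 2,6-lutidine, CH2Cl2, −78 → 0 °C
Reagents that add atoms: tert-butyldimethylsilyl trifluoromethanesulfonate CC(C)(C)[Si](C)(C)OS(=O)(=O)C(F)(F)F
Why: Silylation of the secondary benzylic alcohol with a silyl triflate and a hindered pyridine base proceeds without retro-aldol cleavage and installs the C4-oxygen protecting group that later survives base, Lewis acid and hydrogenolysis.

Step 5
Reactants: 10 the silylated imide
Product: 11 (2S,3S)-2-(benzyloxy)-3-[4-(benzyloxy)-2-fluorophenyl]-3-(tert-butyldimethylsilyloxy)propan-1-ol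
Conditions: LiBH4, MeOH (1 equiv), THF, 0 °C
Reagents that add atoms: none
Why: Reductive cleavage of the N-acyl oxazolidinone by LiBH4 (hydride attacks the exocyclic imide carbonyl) gives the primary alcohol without enolisation of the α-alkoxy centre and returns the auxiliary.

Step 6
Reactants: 11 the primary alcohol
Product: 12 (2R,3S)-2-(benzyloxy)-3-[4-(benzyloxy)-2-fluorophenyl]-3-(tert-butyldimethylsilyloxy)propanal
Conditions: Dess–Martin periodinane, pyridine, CH2Cl2, 0 °C → rt; used at once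
Reagents that add atoms: none
Why: Dess–Martin oxidation under buffered, non-basic conditions gives the α-benzyloxy aldehyde without epimerisation at C2 or β-elimination of the silyloxy group.

Step 7
Reactants: 12 the α-benzyloxy aldehyde; 13 4-bromo-1,2-bis(benzyloxy)benzene
Product: 15 (1R,2S,3S)-2-(benzyloxy)-1-[3,4-bis(benzyloxy)phenyl]-3-[4-(benzyloxy)-2-fluorophenyl]-3-(tert-butyldimethylsilyloxy)propan-1-ol (all-syn), via arylmagnesium bromide 14 (not isolated)
Conditions: 13, Mg turnings, THF, 40 °C; then added to 12 and MgBr2·OEt2 in CH2Cl2, −78 °C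
Reagents that add atoms: none
Why: Grignard addition under Cram-chelate control: magnesium bridges the carbonyl oxygen and the α-benzyloxy oxygen in a five-membered chelate and the aryl group adds to the face away from the C3 substituent, which sets the new carbinol centre (1R, future flavan C2) syn to the 2-benzyloxy group.

Step 8
Reactants: 15 the all-syn fluoroaryl carbinol
Product: 20 (2R,3S,4S)-3,7-bis(benzyloxy)-2-[3,4-bis(benzyloxy)phenyl]-4-(tert-butyldimethylsilyloxy)chroman-8-ol (2,3-cis-3,4-trans), via C8-lithiated fluoroarene alkoxide 16 (not isolated), via aryne alkoxide 17 (not isolated), via 8-lithiochromane 18 (not isolated), via 8-boronate 19 (not isolated)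
Conditions: lithium 2,2,6,6-tetramethylpiperidide (2.3 equiv, from 2,2,6,6-tetramethylpiperidine and n-BuLi), THF, −78 °C, then −78 → −10 °C; B(OMe)3, −78 °C → rt; then 30% H2O2, aq. NaOH, 0 °C
Reagents that add atoms: hydrogen peroxide OO
Why: Deprotonation of the hydroxyl and of C8–H (the one ring-A hydrogen flanked by fluorine and the 7-benzyloxy group) gives 16, which loses LiF on warming to the aryne 17 (triple bond C8a≡C8); the tethered C2 alkoxide adds to C8a, and the C8 aryllithium 18, held between O1 and the 7-oxygen, is captured by B(OMe)3 and oxidised to the phenol, so O1 and the 8-oxygen are placed on neighbouring carbons in one operation. The closest known reaction types are benzyne cyclisations of tethered alkoxides to chromans with capture of the new ortho carbanion by an electrophile, and the borylation–oxidation of aryllithiums. Ring C closes in a 6-exo-dig mode onto the in-plane aryne π bond. No stereocentre is formed: C2, C3 and C4 come unchanged from 15, and because the bond made is O–aryl and not O–C2, the configuration at C2 is retained, which turns the syn C2/C3 relation into the 2,3-cis ring. Regioselectivity of the oxygen addition is needed and is secured twice: the tether from C4a can only reach C8a, and the 7-benzyloxy group beside C8 polarises the aryne so that nucleophiles add at the distal carbon C8a while the negative charge develops at C8 next to the inductively withdrawing oxygen. The hindered amide base and the charged alkoxide should keep amide addition and attack by the neutral 3-O-benzyl oxygen from competing.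

Step 9
Reactants: 20 the chroman-8-ol
Product: 21 (2R,3S,4S)-3,7,8-tris(benzyloxy)-2-[3,4-bis(benzyloxy)phenyl]-4-(tert-butyldimethylsilyloxy)chromane
Conditions: BnBr, K2CO3, Bu4NI (cat.), DMF, 50 °C
Reagents that add atoms: benzyl bromide BrCc1ccccc1
Why: Williamson ether synthesis on the hindered 8-phenol (the only acidic OH) gives the fully protected monomer that serves as both halves of the target.

Step 10
Reactants: 21 the 4-O-silyl monomer (about one quarter of the material)
Product: 22 (2R,3R,4S)-3,7,8-tris(benzyloxy)-2-[3,4-bis(benzyloxy)phenyl]chroman-4-ol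
Conditions: Bu4NF, THF, 0 °C → rt
Reagents that add atoms: none
Why: Fluoride-mediated cleavage of the Si–O bond frees the 4-hydroxyl with the C4 configuration unchanged, since the C4–O bond is not broken and benzyl ethers are inert to Bu4NF.

Step 11
Reactants: 22 the 4-ol (1 equiv, added slowly); 21 the 4-O-silyl monomer (3 equiv, excess recovered)
Product: 23 (2R,3R,4R)-3,7,8-tris(benzyloxy)-2-[3,4-bis(benzyloxy)phenyl]-4-[(2R,3S,4S)-3,7,8-tris(benzyloxy)-2-[3,4-bis(benzyloxy)phenyl]-4-(tert-butyldimethylsilyloxy)chroman-6-yl]chromane (both units 2,3-cis-3,4-trans)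
Conditions: BF3·OEt2 (0.3 equiv), 4 Å molecular sieves, CH2Cl2, −78 → −20 °C
Reagents that add atoms: none
Why: Friedel–Crafts alkylation (the flavan-3,4-diol route to 4-arylflavans) with loss of water: BF3 ionises only the free 4-hydroxyl of 22 (the bulky, weakly basic silyl ether of 21 does not ionise) to a C4 benzylic cation stabilised by O1 and the 7-oxygen, which is attacked by C6 of ring D of 21 (para to O1, ortho to the 7-oxygen and, unlike C5, not hindered by C4) from the face anti to the pseudo-axial 3-benzyloxy group, so the new upper C4 centre is set 3,4-trans.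

Step 12
Reactants: 23 the protected dimer
Product: 24 (2R,3R,4S)-2-(3,4-dihydroxyphenyl)-4-[(2R,3S,4S)-4-(tert-butyldimethylsilyloxy)-2-(3,4-dihydroxyphenyl)-3,7,8-trihydroxychroman-6-yl]chromane-3,7,8-triol
Conditions: H2 (1–3 atm), 20% Pd(OH)2/C, EtOAc–THF 1:1, rt
Reagents that add atoms: none
Why: Hydrogenolysis of the eight aryl and two alkyl benzyl ethers over Pd(OH)2/C leaves the cyclic benzylic ether bonds at C2 intact, and the silyl ether shields the ring-F C4–O bond, which in a free flavan-3,4-diol is itself open to hydrogenolysis.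

Step 13
Reactants: 24 the 4-O-silyl polyphenol
Product: 25 (2R,3R,4S)-2-(3,4-dihydroxyphenyl)-4-[(2R,3R,4S)-2-(3,4-dihydroxyphenyl)-3,4,7,8-tetrahydroxychroman-6-yl]chromane-3,7,8-triol (CNP0143773.2)
Conditions: HF·pyridine, pyridine, THF, 0 °C → rt, argon; chromatography on Sephadex LH-20
Reagents that add atoms: none
Why: Buffered fluoride desilylation breaks only the Si–O bond, so the 4-hydroxyl appears with the 3,4-trans configuration unchanged, and the weakly acidic, oxygen-free medium should avoid both catechol oxidation and ionisation at C4.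

**Compound list**

1 | 2-fluoro-4-hydroxybenzaldehyde | O=Cc1ccc(O)cc1F | starting material
2 | 4-(benzyloxy)-2-fluorobenzaldehyde | O=Cc1ccc(OCc2ccccc2)cc1F | intermediate
3 | (R)-4-benzyloxazolidin-2-one | O=C1N[C@H](Cc2ccccc2)CO1 | starting material
4 | benzyloxyacetyl chloride | O=C(Cl)COCc1ccccc1 | starting material
5 | N-lithio-(R)-4-benzyloxazolidin-2-one | [Li]N1[C@H](Cc2ccccc2)COC1=O | intermediate (not isolated)
6 | (R)-4-benzyl-3-[2-(benzyloxy)acetyl]oxazolidin-2-one | O=C(COCc1ccccc1)N1C(=O)OC[C@H]1Cc1ccccc1 | intermediate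
7 | dibutylboron Z-enolate of 6 | CCCCB(CCCC)O/C(N1C(=O)OC[C@H]1Cc1ccccc1)=C\OCc1ccccc1 | intermediate (not isolated)
8 | dibutylboron aldolate of 9 | O=C(N1C(=O)OC[C@H]1Cc1ccccc1)[C@H](OCc1ccccc1)[C@H](c1ccc(OCc2ccccc2)cc1F)OB(CCCC)CCCC | intermediate (not isolated)
9 | (R)-4-benzyl-3-[(2R,3S)-2-(benzyloxy)-3-[4-(benzyloxy)-2-fluorophenyl]-3-hydroxypropanoyl]oxazolidin-2-one | O=C(N1C(=O)OC[C@H]1Cc1ccccc1)[C@H](OCc1ccccc1)[C@H](c1ccc(OCc2ccccc2)cc1F)O | intermediate
10 | (R)-4-benzyl-3-[(2R,3S)-2-(benzyloxy)-3-[4-(benzyloxy)-2-fluorophenyl]-3-(tert-butyldimethylsilyloxy)propanoyl]oxazolidin-2-one | O=C(N1C(=O)OC[C@H]1Cc1ccccc1)[C@H](OCc1ccccc1)[C@H](c1ccc(OCc2ccccc2)cc1F)O[Si](C)(C)C(C)(C)C | intermediate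
11 | (2S,3S)-2-(benzyloxy)-3-[4-(benzyloxy)-2-fluorophenyl]-3-(tert-butyldimethylsilyloxy)propan-1-ol | OC[C@H](OCc1ccccc1)[C@H](c1ccc(OCc2ccccc2)cc1F)O[Si](C)(C)C(C)(C)C | intermediate
12 | (2R,3S)-2-(benzyloxy)-3-[4-(benzyloxy)-2-fluorophenyl]-3-(tert-butyldimethylsilyloxy)propanal | O=C[C@H](OCc1ccccc1)[C@H](c1ccc(OCc2ccccc2)cc1F)O[Si](C)(C)C(C)(C)C | intermediate
13 | 4-bromo-1,2-bis(benzyloxy)benzene | Brc1ccc(OCc2ccccc2)c(OCc2ccccc2)c1 | starting material
14 | 3,4-bis(benzyloxy)phenylmagnesium bromide | Br[Mg]c1ccc(OCc2ccccc2)c(OCc2ccccc2)c1 | intermediate (not isolated)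
15 | (1R,2S,3S)-2-(benzyloxy)-1-[3,4-bis(benzyloxy)phenyl]-3-[4-(benzyloxy)-2-fluorophenyl]-3-(tert-butyldimethylsilyloxy)propan-1-ol | O[C@H](c1ccc(OCc2ccccc2)c(OCc2ccccc2)c1)[C@H](OCc1ccccc1)[C@H](c1ccc(OCc2ccccc2)cc1F)O[Si](C)(C)C(C)(C)C | intermediate
16 | lithium alkoxide of 15 lithiated at the ring carbon between F and OBn | [Li]O[C@H](c1ccc(OCc2ccccc2)c(OCc2ccccc2)c1)[C@H](OCc1ccccc1)[C@H](c1ccc(OCc2ccccc2)c([Li])c1F)O[Si](C)(C)C(C)(C)C | intermediate (not isolated)
17 | lithium alkoxide carrying the 4-(benzyloxy)benzyne ring (triple bond at the former C–F and C–Li carbons) | [Li]O[C@H](c1ccc(OCc2ccccc2)c(OCc2ccccc2)c1)[C@H](OCc1ccccc1)[C@H](C1=CC=C(OCc2ccccc2)C#C1)O[Si](C)(C)C(C)(C)C | intermediate (not isolated)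
18 | (2R,3S,4S)-3,7-bis(benzyloxy)-2-[3,4-bis(benzyloxy)phenyl]-4-(tert-butyldimethylsilyloxy)-8-lithiochromane | [Li]c1c(OCc2ccccc2)ccc2c1O[C@H](c1ccc(OCc3ccccc3)c(OCc3ccccc3)c1)[C@H](OCc1ccccc1)[C@H]2O[Si](C)(C)C(C)(C)C | intermediate (not isolated)
19 | dimethyl ester of the corresponding chroman-8-ylboronic acid | COB(OC)c1c(OCc2ccccc2)ccc2c1O[C@H](c1ccc(OCc3ccccc3)c(OCc3ccccc3)c1)[C@H](OCc1ccccc1)[C@H]2O[Si](C)(C)C(C)(C)C | intermediate (not isolated)
20 | (2R,3S,4S)-3,7-bis(benzyloxy)-2-[3,4-bis(benzyloxy)phenyl]-4-(tert-butyldimethylsilyloxy)chroman-8-ol | Oc1c(OCc2ccccc2)ccc2c1O[C@H](c1ccc(OCc3ccccc3)c(OCc3ccccc3)c1)[C@H](OCc1ccccc1)[C@H]2O[Si](C)(C)C(C)(C)C | intermediate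
21 | (2R,3S,4S)-3,7,8-tris(benzyloxy)-2-[3,4-bis(benzyloxy)phenyl]-4-(tert-butyldimethylsilyloxy)chromane | C(c1ccccc1)Oc1c(OCc2ccccc2)ccc2c1O[C@H](c1ccc(OCc3ccccc3)c(OCc3ccccc3)c1)[C@H](OCc1ccccc1)[C@H]2O[Si](C)(C)C(C)(C)C | intermediate
22 | (2R,3R,4S)-3,7,8-tris(benzyloxy)-2-[3,4-bis(benzyloxy)phenyl]chroman-4-ol | C(c1ccccc1)Oc1c(OCc2ccccc2)ccc2c1O[C@H](c1ccc(OCc3ccccc3)c(OCc3ccccc3)c1)[C@H](OCc1ccccc1)[C@H]2O | intermediate
23 | deca-O-benzyl 4-O-silyl (4→6) dimer: (2R,3R,4R)-3,7,8-tris(benzyloxy)-2-[3,4-bis(benzyloxy)phenyl]-4-[(2R,3S,4S)-3,7,8-tris(benzyloxy)-2-[3,4-bis(benzyloxy)phenyl]-4-(tert-butyldimethylsilyloxy)chroman-6-yl]chromane | C(c9ccccc9)Oc1ccc([C@H]2Oc3c(ccc(OCc9ccccc9)c3OCc9ccccc9)[C@H](c3cc4c(c(OCc9ccccc9)c3OCc9ccccc9)O[C@H](c3ccc(OCc9ccccc9)c(OCc9ccccc9)c3)[C@H](OCc9ccccc9)[C@H]4O[Si](C)(C)C(C)(C)C)[C@H]2OCc9ccccc9)cc1OCc9ccccc9 | intermediate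
24 | (2R,3R,4S)-2-(3,4-dihydroxyphenyl)-4-[(2R,3S,4S)-4-(tert-butyldimethylsilyloxy)-2-(3,4-dihydroxyphenyl)-3,7,8-trihydroxychroman-6-yl]chromane-3,7,8-triol | Oc1ccc([C@H]2Oc3c(ccc(O)c3O)[C@H](c3cc4c(c(O)c3O)O[C@H](c3ccc(O)c(O)c3)[C@H](O)[C@H]4O[Si](C)(C)C(C)(C)C)[C@H]2O)cc1O | intermediate
25 | (2R,3R,4S)-2-(3,4-dihydroxyphenyl)-4-[(2R,3R,4S)-2-(3,4-dihydroxyphenyl)-3,4,7,8-tetrahydroxychroman-6-yl]chromane-3,7,8-triol | Oc1ccc([C@H]2Oc3c(ccc(O)c3O)[C@H](c3cc4c(c(O)c3O)O[C@H](c3ccc(O)c(O)c3)[C@H](O)[C@H]4O)[C@H]2O)cc1O | target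

**Step count and risks**

Total step count: 13. Longest linear sequence: 12 steps (steps 1 and 3–13, or equally steps 2–13).

Steps most likely to fail:

Step 8. The aryne may be diverted before ring closure (amide addition, attack by the neutral 3-O-benzyl oxygen, a 1,3-silyl shift in the alkoxide), or the aryllithium may be quenched before borate capture. Fallback: ring C is closed by a palladium-catalysed intramolecular aryl etherification, a known O–aryl bond formation that also retains C2, on a bromide that already carries the 8-oxygen. The fallback sets out from 6. Commercial 2-bromo-3-hydroxy-4-methoxybenzaldehyde is demethylated (BBr3, CH2Cl2) to 2-bromo-3,4-dihydroxybenzaldehyde F1 and benzylated (BnBr, K2CO3, DMF) to 3,4-bis(benzyloxy)-2-bromobenzaldehyde F2. F2 replaces 2 in steps 3 to 7, which should give in turn the syn-aldol adduct F3, its silyl ether F4, the primary alcohol F5, the aldehyde F6 and the all-syn bromoaryl carbinol F7. F7 with Pd(OAc)2, 2-(di-tert-butylphosphino)-1,1'-binaphthyl and Cs2CO3 in toluene at 80 °C should cyclise to 21, where the route is rejoined; step 9 is then not needed.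

Step 11. The cation from 22 may be taken up by ring A of a second molecule of 22 or of the product (self-condensation and over-alkylation to oligomers) instead of by 21. Fallback: the nucleophilic C6 of the electrophile is capped. The fallback sets out from 22, which is brominated at C6 (N-bromosuccinimide, CH2Cl2, −20 °C) to the 6-bromochroman-4-ol F8. F8 is coupled with one equivalent of 21 under the conditions of step 11 to the 6-bromo dimer F9. Hydrogenolysis as in step 12 with NaOAc added removes bromine and benzyl groups together and returns the route at 24.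

Step 7. Facial selectivity in the aryl addition may be poor through competition of the non-chelated Felkin–Anh pathway. Fallback: the carbinol centre is set by hydride delivery instead of aryl delivery. The fallback sets out from 12. Addition of 14 in THF without MgBr2·OEt2 is accepted to give 15 together with its (1S) epimer F10, and the mixture is oxidised (Dess–Martin periodinane, CH2Cl2) to the single aryl ketone F11. F11 is reduced with K[sec-Bu3BH] in THF at −78 °C, where polar Felkin–Anh control (hydride anti to the α-benzyloxy group, no chelation by potassium) should give the 1,2-syn alcohol 15, where the route is rejoined.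

**Further compounds**

F1 | step 8 | 2-bromo-3,4-dihydroxybenzaldehyde | O=Cc1ccc(O)c(O)c1Br
F2 | step 8 | 3,4-bis(benzyloxy)-2-bromobenzaldehyde | O=Cc1ccc(OCc2ccccc2)c(OCc2ccccc2)c1Br
F3 | step 8 | (R)-4-benzyl-3-[(2R,3S)-2-(benzyloxy)-3-[3,4-bis(benzyloxy)-2-bromophenyl]-3-hydroxypropanoyl]oxazolidin-2-one | O=C(N1C(=O)OC[C@H]1Cc1ccccc1)[C@H](OCc1ccccc1)[C@H](c1ccc(OCc2ccccc2)c(OCc2ccccc2)c1Br)O
F4 | step 8 | (R)-4-benzyl-3-[(2R,3S)-2-(benzyloxy)-3-[3,4-bis(benzyloxy)-2-bromophenyl]-3-(tert-butyldimethylsilyloxy)propanoyl]oxazolidin-2-one | O=C(N1C(=O)OC[C@H]1Cc1ccccc1)[C@H](OCc1ccccc1)[C@H](c1ccc(OCc2ccccc2)c(OCc2ccccc2)c1Br)O[Si](C)(C)C(C)(C)C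
F5 | step 8 | (2S,3S)-2-(benzyloxy)-3-[3,4-bis(benzyloxy)-2-bromophenyl]-3-(tert-butyldimethylsilyloxy)propan-1-ol | OC[C@H](OCc1ccccc1)[C@H](c1ccc(OCc2ccccc2)c(OCc2ccccc2)c1Br)O[Si](C)(C)C(C)(C)C
F6 | step 8 | (2R,3S)-2-(benzyloxy)-3-[3,4-bis(benzyloxy)-2-bromophenyl]-3-(tert-butyldimethylsilyloxy)propanal | O=C[C@H](OCc1ccccc1)[C@H](c1ccc(OCc2ccccc2)c(OCc2ccccc2)c1Br)O[Si](C)(C)C(C)(C)C
F7 | step 8 | (1R,2S,3S)-2-(benzyloxy)-1-[3,4-bis(benzyloxy)phenyl]-3-[3,4-bis(benzyloxy)-2-bromophenyl]-3-(tert-butyldimethylsilyloxy)propan-1-ol | O[C@H](c1ccc(OCc2ccccc2)c(OCc2ccccc2)c1)[C@H](OCc1ccccc1)[C@H](c1ccc(OCc2ccccc2)c(OCc2ccccc2)c1Br)O[Si](C)(C)C(C)(C)C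
F8 | step 11 | (2R,3R,4S)-3,7,8-tris(benzyloxy)-2-[3,4-bis(benzyloxy)phenyl]-6-bromochroman-4-ol | C(c1ccccc1)Oc1c(OCc2ccccc2)c(Br)cc2c1O[C@H](c1ccc(OCc3ccccc3)c(OCc3ccccc3)c1)[C@H](OCc1ccccc1)[C@H]2O
F9 | step 11 | 6-bromo derivative of 23 (bromine at C6 of ring A of the upper unit; spatial arrangement as in 23) | C(c9ccccc9)Oc1ccc([C@H]2Oc3c(cc(Br)c(OCc9ccccc9)c3OCc9ccccc9)[C@H](c3cc4c(c(OCc9ccccc9)c3OCc9ccccc9)O[C@H](c3ccc(OCc9ccccc9)c(OCc9ccccc9)c3)[C@H](OCc9ccccc9)[C@H]4O[Si](C)(C)C(C)(C)C)[C@H]2OCc9ccccc9)cc1OCc9ccccc9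
F10 | step 7 | (1S,2S,3S)-2-(benzyloxy)-1-[3,4-bis(benzyloxy)phenyl]-3-[4-(benzyloxy)-2-fluorophenyl]-3-(tert-butyldimethylsilyloxy)propan-1-ol | O[C@@H](c1ccc(OCc2ccccc2)c(OCc2ccccc2)c1)[C@H](OCc1ccccc1)[C@H](c1ccc(OCc2ccccc2)cc1F)O[Si](C)(C)C(C)(C)C
F11 | step 7 | (2R,3S)-2-(benzyloxy)-1-[3,4-bis(benzyloxy)phenyl]-3-[4-(benzyloxy)-2-fluorophenyl]-3-(tert-butyldimethylsilyloxy)propan-1-one | O=C(c1ccc(OCc2ccccc2)c(OCc2ccccc2)c1)[C@H](OCc1ccccc1)[C@H](c1ccc(OCc2ccccc2)cc1F)O[Si](C)(C)C(C)(C)C
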